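The earlier runs and the new flask are calculated for substances that don't exist, and the scatter is random.

At late times the earlier runs agree: at 20.0 h, alder (19 mM free catalyst) and oak (44 mM) hold target plus starting material of 93.0 % and 93.0 % of the charge, although oak carries more catalyst. Within the scatter, the missing share does not follow the catalyst.

the same everywhere: starting material 0.80 M

| flask | second substrate | reagent | protic impurity | free catalyst | remark | time |
|---|---|---|---|---|---|---|
| alder | 0.40 M | 1.2 M | 0.080 M | 19 mM | run made earlier |  |
| oak | 0.40 M | 1.2 M | 0.080 M | 44 mM | run made earlier |  |
| violet | 0.400 M | 1.20 M | 0.0800 M | 25 mM |  | 40 h |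
| grey | 0.400 M | 1.20 M | 0.0800 M | 30 mM |  | 40 h |
| blue | 0.400 M | 1.20 M | 0.0800 M | 50 mM |  | 40 h |

| run | time / h | target / % | starting material / % |
|---|---|---|---|
| alder | 1.50 | 9 | 82 |
| alder | 4.00 | 26 | 64 |
| alder | 8.00 | 49 | 46 |
| alder | 20.0 | 82 | 11 |
| oak | 2.50 | 41 | 51 |
| oak | 8.00 | 81 | 12 |
| oak | 12.0 | 87 | 2 |
| oak | 20.0 | 93 | 0 |

(scatter of a reading: 1.5 percentage points)

- amount of target at the end, in percent of the starting material charged for violet, grey, blue, in this order
- the course of these numbers from the first flask to the last (rises all the way / falls all the way / falls, then rises / rises, then falls / hardly changes)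

- the analysis behind the earlier runs scatters by 1.5 percentage points, standard deviation
- "hardly changes" means that all values lie within two and a half points (for a concentration: within two and a half percent of the largest)

My own estimate treats that loss as a one-to-one quench of starting material by protic impurity, by its charge the limiting reagent of this side path. The quench capacity, c(protic impurity) over c(starting material) as charged, is then 10.0 %. The share missing in alder at 20.0 h, 7.00 %, is a reading and stands below it. The three flasks carry more free catalyst than alder, and 40 h is twice the time at which alder held 11 % starting material. So I expect conversion to be nearly complete and the target to lie between 90.0 % and 93.0 %, in a course that hardly changes.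

The forecast gives one point inside that band: 92 %, 92 %, 92 %, hardly changes, with the loss assigned “most plausibly by stoichiometric quenching with the protic impurity”.

The flasks give 90.0 %, 90.1 %, 90.6 %: hardly changes.

    second substrate + free catalyst ⇌ catalyst intermediate B (K = 43.0 /M, k = 33.0 /M/h)
    reagent + catalyst intermediate B → free catalyst + second product (k = 2.70 /M/h)
    reagent + catalyst intermediate A → free catalyst + target (k = 280 /M/h)
    starting material + free catalyst ⇌ catalyst intermediate A (K = 1.20 /M, k = 18.0 /M/h)
    starting material + protic impurity → quenched substrate (k = 1.10 /M/h)

Violet ends at 90.0 % target. At 40.0 h, violet keeps 0.34 % of its protic impurity and holds 9.97 % quenched substrate; the capacity times the impurity used gives 9.97 %. Blue keeps 6.2 % of its protic impurity and 0 % of its starting material at 40.0 h, so the capacity gives 9.38 % quenched substrate and 90.6 % target, and blue holds 9.38 % and 90.6 %.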